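**Retrosynthetic overview**
1. Tangeretin 14 comes from the 3-chloroflavone 13 by hydrogenolysis of C3–Cl. The feature used is that C3 of ring C is a lone CH between C2 (which carries ring B) and the C4 carbonyl, so ring C is a 2-arylbenzofuran-3-one plus one carbon placed into its C2–C3 bond.
2. 13 comes from the 3-silyloxybenzofuran 9 and chloroform 10: dichlorocarbene insertion into the furan C2=C3 bond forms C2–C3 and C3–C4 and enlarges the five-membered O-ring to ring C.
3. 9 comes from benzofuranone 8, and 8 from deoxybenzoin 6 (α-bromination, 5-exo O-alkylation, then O-silylation).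
4. 6 comes from phenol 4 and acid 5 (ortho C-acylation); 4 comes from 1 (ortho-lithiation, borylation, oxidation).
5. Ring order: rings A and B are bought; the furanone ring is closed on ring A in step 3 and expanded to ring C in step 5.

Key step: step 5

Remark: the target is achiral, and the stereocentres of 7, 8 and 11 form racemic and vanish later. The enol oxygen carries a TBS group because the 3-benzofuranolate is a phenol-like leaving group, so a trimethylsilyl ether would probably be cleaved by tert-butoxide before the carbene arrives.

**Route**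

Step 1
Reactants: 1 1,2,3,4-tetramethoxybenzene
Product: 4 2,3,4,5-tetramethoxyphenol, via (2,3,4,5-tetramethoxyphenyl)lithium 2 (not isolated), via lithium aryltrimethoxyborate 3 (not isolated)
Conditions: n-BuLi, TMEDA, THF, 0 °C to rt; B(OMe)3, –78 °C to rt; AcOH, 30% aq H2O2, 0 °C to rt; aq Na2S2O3
Reagents that add atoms: hydrogen peroxide, OO
Why: Directed ortho-metalation at the one kind of ring C–H (next to a methoxy group), borylation of the aryllithium and oxidation of the C–B bond to C–O is a standard arene hydroxylation sequence, and the mild acidic peroxide limits over-oxidation of the electron-rich phenol.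

Step 2
Reactants: 4 2,3,4,5-tetramethoxyphenol; 5 4-methoxyphenylacetic acid
Product: 6 1-(2-hydroxy-3,4,5,6-tetramethoxyphenyl)-2-(4-methoxyphenyl)ethan-1-one
Conditions: BF3·OEt2 (solvent), 85 °C, Ar; then aq NaOAc
Reagents that add atoms: none
Why: BF3-mediated Friedel–Crafts C-acylation of a phenol by an arylacetic acid (the one-pot deoxybenzoin synthesis) can only occur at C6, the single free position, which lies ortho to the hydroxyl and gives the chelated ortho-hydroxy ketone.

Step 3
Reactants: 6 1-(2-hydroxy-3,4,5,6-tetramethoxyphenyl)-2-(4-methoxyphenyl)ethan-1-one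
Product: 8 4,5,6,7-tetramethoxy-2-(4-methoxyphenyl)-1-benzofuran-3(2H)-one (racemic), via α-bromo ketone 7 (not isolated)
Conditions: PhNMe3Br3, THF, 0 °C to rt; filter, concentrate; K2CO3, degassed acetone, rt, Ar; cold dilute HCl
Reagents that add atoms: none
Why: The doubly activated benzylic CH2 enolises easily and is α-brominated selectively by the tribromide (ring A has no free position), and the ortho phenoxide then displaces the bromide in a 5-exo-tet intramolecular Williamson etherification, as in coumaranone syntheses; the C2 stereocentre forms racemic and is removed in step 4.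

Step 4
Reactants: 8 4,5,6,7-tetramethoxy-2-(4-methoxyphenyl)-1-benzofuran-3(2H)-one
Product: 9 3-(tert-butyldimethylsilyloxy)-4,5,6,7-tetramethoxy-2-(4-methoxyphenyl)-1-benzofuran
Conditions: TBSOTf, Et3N, CH2Cl2, 0 °C, Ar; rapid filtration through Et3N-deactivated silica
Reagents that add atoms: tert-butyldimethylsilyl trifluoromethanesulfonate, CC(C)(C)[Si](C)(C)OS(=O)(=O)C(F)(F)F
Why: Soft enolisation and O-silylation of a ketone with a silyl triflate and Et3N is standard silyl enol ether formation, favoured here by the acidity of C2–H and by aromatisation to the benzofuran.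

Step 5
Reactants: 9 3-(tert-butyldimethylsilyloxy)-4,5,6,7-tetramethoxy-2-(4-methoxyphenyl)-1-benzofuran; 10 chloroform
Product: 13 3-chloro-5,6,7,8-tetramethoxy-2-(4-methoxyphenyl)-4H-chromen-4-one, via dichlorocyclopropane adduct 11 (not isolated), via 4-silyloxyflavylium chloride 12 (not isolated)
Conditions: KOt-Bu (solid, in portions), 10 in excess, toluene–hexane, –20 °C to rt, Ar; aq NH4Cl
Reagents that add atoms: none
Why: Proposed new method: dichlorocarbene, formed from 10 by α-elimination with KOt-Bu, should add in a concerted [2+1] manner to the furan C2=C3 bond of 9 to give the cis-fused gem-dichlorocyclopropane 11; the endo chloride then ionises with disrotatory two-electron electrocyclic cleavage of the former C2–C3 bond (cyclopropyl-to-allyl cation opening) to the 4-silyloxyflavylium ion 12, and chloride takes the silyl group to leave the C4 carbonyl and the C2=C3 double bond of 13. The closest known reaction types are the dihalocarbene ring expansion of cyclic silyl enol ethers to 2-halo-2-enones and the Ciamician–Dennstedt-type one-carbon insertion into benzo-fused five-membered heteroarenes, neither shown on a 2-aryl-3-silyloxybenzofuran. Ring C is thus closed by ring expansion of the five-membered O-heterocycle and not by a cyclisation, the new carbon becoming C3 bonded to C2 and C4. No stereocentre remains in 13, since the two stereocentres of 11 come from suprafacial addition (cis fusion is the only possibility) and are erased on opening. The step needs the carbene to choose the C2=C3 bond and the cyclopropane to open at its internal bond: ring A has no hydrogen and ring B is a less nucleophilic anisole, so the doubly oxygenated enol ether is the preferred site, and the developing cation is flanked by the ring oxygen, the silyloxy group and the 4-methoxyphenyl group, which with the strain of the bicyclo[3.1.0] unit should drive internal-bond cleavage below room temperature.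

Step 6
Reactants: 13 3-chloro-5,6,7,8-tetramethoxy-2-(4-methoxyphenyl)-4H-chromen-4-one
Product: 14 tangeretin, 5,6,7,8-tetramethoxy-2-(4-methoxyphenyl)-4H-chromen-4-one
Conditions: Pd(OAc)2 (5 mol %), XPhos (10 mol %), HCO2Na, DMF–H2O, 80 °C
Reagents that add atoms: none
Why: Palladium-catalysed transfer hydrodehalogenation, in which zerovalent palladium on a bulky electron-rich phosphine inserts into the C3–Cl bond of the α-chloro enone, formate supplies hydride with loss of CO2 and reductive elimination gives C3–H, should leave the chromone C2=C3 bond and the five methoxy groups untouched.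

**Compound list**
1 | 1,2,3,4-tetramethoxybenzene | COc1ccc(OC)c(OC)c1OC | starting material
2 | (2,3,4,5-tetramethoxyphenyl)lithium | [Li]c1cc(OC)c(OC)c(OC)c1OC | intermediate
3 | lithium trimethoxy(2,3,4,5-tetramethoxyphenyl)borate | [Li+].CO[B-](OC)(OC)c1cc(OC)c(OC)c(OC)c1OC | intermediate
4 | 2,3,4,5-tetramethoxyphenol | COc1cc(O)c(OC)c(OC)c1OC | intermediate
5 | 4-methoxyphenylacetic acid | COc1ccc(CC(O)=O)cc1 | starting material
6 | 1-(2-hydroxy-3,4,5,6-tetramethoxyphenyl)-2-(4-methoxyphenyl)ethan-1-one | COc1ccc(CC(=O)c2c(O)c(OC)c(OC)c(OC)c2OC)cc1 | intermediate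
7 | 2-bromo-1-(2-hydroxy-3,4,5,6-tetramethoxyphenyl)-2-(4-methoxyphenyl)ethan-1-one (racemic) | COc1ccc(cc1)C(Br)C(=O)c1c(O)c(OC)c(OC)c(OC)c1OC | intermediate
8 | 4,5,6,7-tetramethoxy-2-(4-methoxyphenyl)-1-benzofuran-3(2H)-one (racemic) | COc1ccc(cc1)C1Oc2c(OC)c(OC)c(OC)c(OC)c2C1=O | intermediate
9 | 3-(tert-butyldimethylsilyloxy)-4,5,6,7-tetramethoxy-2-(4-methoxyphenyl)-1-benzofuran | COc1ccc(cc1)-c1oc2c(OC)c(OC)c(OC)c(OC)c2c1O[Si](C)(C)C(C)(C)C | intermediate
10 | chloroform | ClC(Cl)Cl | starting material
11 | tert-butyl{[1,1-dichloro-3,4,5,6-tetramethoxy-1a-(4-methoxyphenyl)-1,1a-dihydro-6bH-cyclopropa[b][1]benzofuran-6b-yl]oxy}dimethylsilane (racemic, cis-fused) | COc1ccc(cc1)C12Oc3c(OC)c(OC)c(OC)c(OC)c3C1(O[Si](C)(C)C(C)(C)C)C2(Cl)Cl | intermediate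
12 | 4-(tert-butyldimethylsilyloxy)-3-chloro-5,6,7,8-tetramethoxy-2-(4-methoxyphenyl)chromenylium chloride | COc1ccc(cc1)-c1[o+]c2c(OC)c(OC)c(OC)c(OC)c2c(O[Si](C)(C)C(C)(C)C)c1Cl.[Cl-] | intermediate
13 | 3-chloro-5,6,7,8-tetramethoxy-2-(4-methoxyphenyl)-4H-chromen-4-one | COc1ccc(cc1)-c1oc2c(OC)c(OC)c(OC)c(OC)c2c(=O)c1Cl | intermediate
14 | tangeretin, 5,6,7,8-tetramethoxy-2-(4-methoxyphenyl)-4H-chromen-4-one | COc1ccc(-c2cc(=O)c3c(OC)c(OC)c(OC)c(OC)c3o2)cc1 | target

**Step count**
Total: 6 steps. Longest linear sequence: 6 steps (1 to 14); 5 and 10 enter as purchased materials.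

**Steps most likely to fail**

1. Step 5 (proposed new method). The silyl ether may be cleaved by tert-butoxide before cyclopropanation, after which the free enolate would be C-alkylated by the carbene at C2. The cyclopropane may also fragment at an external bond, or the base may open the pyranone once formed. The fallback uses known chemistry, sets out from 4 and returns at 14. BF3·OEt2-mediated C-acetylation of 4 with acetic acid should give 1-(2-hydroxy-3,4,5,6-tetramethoxyphenyl)ethan-1-one F1. Claisen–Schmidt condensation of this with 4-methoxybenzaldehyde (KOH, EtOH) should give (E)-1-(2-hydroxy-3,4,5,6-tetramethoxyphenyl)-3-(4-methoxyphenyl)prop-2-en-1-one F2. Oxidative cyclisation of the 2'-hydroxychalcone with catalytic I2 in DMSO at 130 °C should then give 14.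

2. Step 3. The tribromide may oxidise the electron-rich, para-oxygenated phenol ring instead of brominating the α-position, and the enolisable 2-arylbenzofuranone may autoxidise at C2 during cyclisation and isolation. The fallback sets out from 4 and returns at 8, forming the C–O bond first and the C–C bond last. O-Alkylation of 4 with methyl 2-bromo-2-(4-methoxyphenyl)acetate (K2CO3, acetone) should give methyl 2-(4-methoxyphenyl)-2-(2,3,4,5-tetramethoxyphenoxy)acetate F3. Saponification (LiOH, THF–H2O, then acid) should give 2-(4-methoxyphenyl)-2-(2,3,4,5-tetramethoxyphenoxy)acetic acid F4. Intramolecular Friedel–Crafts acylation at the only free ring position in Eaton's reagent (P2O5 in MeSO3H, rt) should close the furanone ring to 8. That closure carries its own risk of decarbonylation of the acylium ion, so it is kept as the reserve and not the main line.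

3. Step 6. Oxidative addition into the C3–Cl bond, which sits on the electron-rich α-carbon of a vinylogous ester, may be slow, and forcing the reduction may saturate the C2=C3 bond. The fallback sets out from 9 and returns at 14, changing the halogen at the carbene stage. Ring expansion of 9 with dibromocarbene (CHBr3, KOt-Bu, toluene–hexane, –20 °C to rt) should give 3-bromo-5,6,7,8-tetramethoxy-2-(4-methoxyphenyl)-4H-chromen-4-one F5. Its weaker C–Br bond should be cleaved under mild conditions with Pd(PPh3)4 and HCO2Na in DMF at 80 °C to give 14.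

**Further compounds**
F1 | step 5 | 1-(2-hydroxy-3,4,5,6-tetramethoxyphenyl)ethan-1-one | CC(=O)c1c(O)c(OC)c(OC)c(OC)c1OC
F2 | step 5 | (E)-1-(2-hydroxy-3,4,5,6-tetramethoxyphenyl)-3-(4-methoxyphenyl)prop-2-en-1-one | COc1ccc(/C=C/C(=O)c2c(O)c(OC)c(OC)c(OC)c2OC)cc1
F3 | step 3 | methyl 2-(4-methoxyphenyl)-2-(2,3,4,5-tetramethoxyphenoxy)acetate (racemic) | COC(=O)C(Oc1cc(OC)c(OC)c(OC)c1OC)c1ccc(OC)cc1
F4 | step 3 | 2-(4-methoxyphenyl)-2-(2,3,4,5-tetramethoxyphenoxy)acetic acid (racemic) | OC(=O)C(Oc1cc(OC)c(OC)c(OC)c1OC)c1ccc(OC)cc1
F5 | step 6 | 3-bromo-5,6,7,8-tetramethoxy-2-(4-methoxyphenyl)-4H-chromen-4-one | COc1ccc(cc1)-c1oc2c(OC)c(OC)c(OC)c(OC)c2c(=O)c1Br
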